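## The problem

The target is a germacranolide. Its ten-membered carbocycle (C1–C10) is trans-fused across C7–C8 to a γ-lactone (C11, C12, ring oxygen on C8). It also carries a trans-1,10-oxirane, a (4Z)-trisubstituted alkene and two angelates, one on the allylic C6 carbinol and one on the tertiary C11 carbinol.

Six stereocentres (1R, 6R, 7S, 8R, 10R, 11R) have to be set. C10 and C11 are fully substituted carbinol carbons with no neighbour that could induce them, so they should come from the chiral pool. C7 and C8 are a syn pair that an aldol reaction can deliver, C6 can be read from C7, and C1 can be read from C10.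

The medium ring is the central difficulty: closing a ten-membered ring directly fights entropy and transannular strain, and a Z-trisubstituted ring alkene is hard to impose by olefination or metathesis.

Three groups are fragile and belong at the very end. Angelates isomerise to tiglates and are cleaved by nucleophiles. The 1,10-epoxide of a germacrene cyclises across the ring under acid. The lactone does not survive organomagnesium reagents.

The enabling feature is the 1,4 relationship between oxygen-bearing C1 and the C4=C5 alkene. With C1 as a ketone and C4≡C5 as an alkyne the ring is a cyclodec-4-yn-1-one. That is exactly what fragmentation of a 2,3-epoxycyclopentanone (C4 carbonyl, C1/C5 oxirane) fused to a seven-membered ring (C5–C10 plus C1) gives. In that alkynone the C6 hydroxyl is propargylic and can steer a methyl group to C4, and the C10 hydroxyl is α to the C1 carbonyl and can steer a hydride to C1.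

## Retrosynthesis

**C11 ester.** The target 45 is cut at the C11 O–acyl bond to the hydroxy epoxy lactone 44 and the angeloyl donor 38. This ester is the most hindered and the most prone to isomerise, so it goes on last. The forward step must acylate a tertiary alkoxide without Z→E isomerisation.

**Oxirane, lactone, C6 ester.** The C1–O bond of the oxirane in 44 is cut to the diol lactone 42, where the C10 oxygen displaces an activated C1 oxygen with inversion. Epoxidising a 1(10)-alkene next to C4=C5 would offer no regio- or face control. The O8–C12 lactone bond of 42 is cut to pentaol 40, because C12 has to travel as a protected CH2OH through the Grignard step; 40 is the protected 39 laid bare. The C6 ester of 39 is cut to the allylic alcohol 36 and the same donor 38. Each forward step then addresses the only hydroxyl of its class: the single free alcohol in 36, the single primary alcohol in 40, the single secondary alcohol in 42.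

**Angeloyl donor.** The mixed anhydride 38 is cut at its anhydride C–O bond to angelic acid 37 and 2,4,6-trichlorobenzoyl chloride. One batch serves both esterifications, and the hindered aroyl half directs alcohols and alkoxides to the angeloyl carbonyl.

**C4 methyl.** The C4–CH3 and C5–H bonds of 36 are cut to the cyclodecyne 34. A syn addition across a ring alkyne can only give the cis ring alkene, which olefination or metathesis could not guarantee. The forward step needs the C6 alkoxide to send methyl to C4.

**C1 carbinol.** The acetonide 34 comes from diol 33, and the C1–H bond of 33 is cut to the α-hydroxy ketone 32. The C10 hydroxyl must direct the hydride so that the diol is anti.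

**Ring (key cut).** Ketone 32 is the desilylated form of alkynone 31. In 31 the C1 carbonyl and the C4≡C5 alkyne are reconnected through the C1–C5 bond and an oxirane oxygen, giving the bicyclic epoxy ketone 29. Ring expansion by σ-bond cleavage has no entropic cost, in contrast to any direct closure of the ten-membered ring. The precursor 29 contains only five- and seven-membered rings. The forward step needs a hydrazone at C4 and nothing else.

**Oxirane and C6 carbinol of the bicycle.** The oxirane of 29 is cut back to the ring-fusion alkene. The C4 carbonyl is masked as a dioxolane (28, 27), and the C6 carbinol of 27 is traced to the ketone 26. The forward steps ask for a hydride on the face opposite the C7 side chain and a hydroxyl-directed epoxidation.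

**C5–C6 bond.** The seven-membered ring of 26 is cut at C5–C6 to the bromo Weinreb amide 24 (vinyl anion plus acyl donor). This cut leaves C6 as a carbonyl, so no stereocentre is made during ring closure. It also keeps C5 sp2 throughout, so the C6 oxygen never sits β to an enolisable C4 carbonyl. Closing the five-membered ring by an acid-mediated Nazarov reaction, or closing at C7–C8, would expose acid-labile groups or set stereocentres in a cyclisation.

**C7–C8 bond.** Amide 24 goes back through 23 to the aldol adduct 22, which is cut at C7–C8 into the imide 20 (C6, C7, C11–C13) and the aldehyde 14 (C1–C5, C8–C10, C14). An auxiliary-controlled syn aldol sets C7 and C8 together, and the two fragments are of similar size.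

**Cyclopentenone fragment.** Aldehyde 14 is traced through 13, 12 and 10 to the cyclopentenone 9. The C1=C5 bond of 9 is cut by a retro-aldol condensation to the 1,4-diketone 8, and the C1–C2 bond of its ketal 7 is cut to lactone 4 and bromide 5. Lactone 4 is (R)-citramalic acid 1 with the β-carboxyl reduced, via dioxolanone 2, so C10 comes from the pool.

**Imide fragment.** Imide 20 is cut at the N-acyl bond to acid 17 and oxazolidinone 18. Acid 17 is again 1, now reduced to triol 15 and carried as acetonide 16 before re-oxidation of C6. The same pool acid supplies C11.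

## Roads not taken

**Alternative 1:** Nitrile oxide cycloaddition. The cut is at C8–C9 and O–C10. The open-chain aldoxime A2 would be oxidised (NaOCl) to a nitrile oxide that adds across its 1,1-disubstituted C9=C10 alkene, giving the isoxazoline-bridged carbocycle A1.
- Merits: ring and tertiary C10–O bond form in one step with the normal regiochemistry; C12 travels as an ester at the right oxidation level; the Z-alkene is made before ring closure.
- Weak points: a ten-membered closure must compete with nitrile oxide dimerisation; C10 is set in a macrocyclic transition state with only remote control; A2 needs a stereodefined Z-trisubstituted alkene flanked by C6 and C7, which is a multistep task. N–O cleavage, C8 reduction and lactonisation follow.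
- Comparison: this road is better in oxidation-level economy and avoids an organolithium ring closure. The chosen plan sets against it a ring formation that is unimolecular and needs no dilution, and a C10 centre taken from the pool.

**Alternative 2:** Photocycloaddition and cycloreversion. The cut is at C4–C5 and C1–C10. Enone lactone A4 and 1-methylcyclobutene A5 would give the tricyclic photoadduct A3. Heating would then break the cyclobutane the other way (C1–C4 and C5–C10) to a cyclodeca-1(10),4-dien-6-one.
- Merits: by far the shortest; ring, both methyl-bearing carbons and the lactone come from two simple partners.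
- Weak points: the photoaddition must be head-to-head and face-selective on a β-methyl enone. The thermolysis gives the diene geometry set by orbital symmetry and ring strain, normally E,E, at temperatures where germacradienes undergo Cope rearrangement, whereas the target needs 4Z. The C1=C10 alkene must then be epoxidised selectively beside C4=C5.
- Comparison: in step count this road is clearly superior. The chosen plan sets against it that alkene geometry (syn addition to an alkyne) and epoxide configuration (SN2 closure) each have a dedicated controlling step.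

**Alternative 3:** Nozaki–Hiyama–Kishi closure. The cut is at C5–C6. The iodo aldehyde A7 would be closed with CrCl2 and catalytic NiCl2 to the C6 carbinol A6, one acylation from the target.
- Merits: the most convergent; the coupling tolerates epoxide, lactone and ester; the vinyl iodide geometry is retained.
- Weak points: it is a true macrocyclisation to a strained ring (dilution, large excess of CrCl2). C6 is decided in the macrocyclic transition state. The aldehyde of A7 is α-branched with a β-acyloxy group, so epimerisation at C7 and β-elimination threaten. A Z-trisubstituted vinyl iodide is needed. The tertiary angelate is already present and may migrate to the new C6 alkoxide.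
- Comparison: this road probably has the shorter longest linear sequence. The chosen plan sets against it a ring formed without macrocyclisation, C6 set on a rigid bicyclic ketone, and the C4 methyl and Z geometry made in one step.

Key step: step 20

Remark on the chemistry (assumptions): atoms are labelled C1–C15 by germacrane numbering throughout; the oxirane of 28–30 is drawn syn to the C6 hydroxyl, but its configuration is lost in step 20 and either face serves; 11 is drawn as one of two trans-dibromides and F8 is a mixture at the phosphonate carbon; keto diol 7 is written open-chain although it will sit largely as its cyclic hemiketal; the mixed anhydride 38 is made in one batch, filtered from the ammonium salt and used as a cold toluene solution for both acylations.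

## Route

Step 1
Reactants: 1 (R)-citramalic acid
Product: 2 2-[(4R)-2,2,4-trimethyl-5-oxo-1,3-dioxolan-4-yl]acetic acid
Conditions: Me2C(OMe)2, TsOH (cat.), rt
Reagents that add atoms: 2,2-dimethoxypropane, COC(C)(C)OC
Why: Acid-catalysed acetalisation engages the α-hydroxy acid as a five-membered dioxolanone in preference to the β-carboxyl, which differentiates the two acids; the pool centre (later C10) is untouched.

Step 2
Reactants: 2 2-[(4R)-2,2,4-trimethyl-5-oxo-1,3-dioxolan-4-yl]acetic acid
Product: 4 (3R)-3-hydroxy-3-methyloxolan-2-one, via hydroxyethyl dioxolanone 3 (not isolated)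
Conditions: BH3·SMe2, THF, 0 °C → rt; MeOH; then TsOH (cat.), CH2Cl2, rt
Reagents that add atoms: none
Why: Borane reduces the free carboxylic acid but not the dioxolanone; under acid the new primary alcohol attacks the activated C1 carbonyl (translactonisation) and acetone is released.

Step 3
Reactants: 4 (3R)-3-hydroxy-3-methyloxolan-2-one; 5 2-(2-bromoethyl)-2-methyl-1,3-dioxolane
Product: 7 (4R)-4,6-dihydroxy-4-methyl-1-(2-methyl-1,3-dioxolan-2-yl)hexan-3-one, via dioxolanylethylmagnesium bromide 6 (not isolated)
Conditions: 5, Mg, THF; then 4 (0.45 equiv), THF, −78 → −20 °C; aq. NH4Cl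
Reagents that add atoms: none
Why: Grignard addition to a lactone: the first equivalent forms the C10 alkoxide, the second adds to C1, and the chelated magnesium hemiketal resists a further addition at low temperature, so the C1–C2 bond is made once.

Step 4
Reactants: 7 (4R)-4,6-dihydroxy-4-methyl-1-(2-methyl-1,3-dioxolan-2-yl)hexan-3-one
Product: 9 3-[(2R)-2,4-dihydroxybutan-2-yl]cyclopent-2-en-1-one, via dihydroxy diketone 8 (not isolated)
Conditions: 1 M HCl, THF, rt; then KOH, MeOH, 40 °C
Reagents that add atoms: water, O
Why: Acetal hydrolysis unveils the 1,4-diketone; the intramolecular aldol condensation can only join C5 (the methyl ketone carbon) to the C1 carbonyl, since C10 has no hydrogen, and gives the 3-substituted cyclopentenone with the C1=C5 bond of the later ring fusion.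

Step 5
Reactants: 9 3-[(2R)-2,4-dihydroxybutan-2-yl]cyclopent-2-en-1-one
Product: 10 3-[(2R)-2,4-bis(triethylsilyloxy)butan-2-yl]cyclopent-2-en-1-one
Conditions: Et3SiOTf (2.5 equiv), 2,6-lutidine, CH2Cl2, −78 → 0 °C
Reagents that add atoms: triethylsilyl triflate, CC[Si](CC)(CC)OS(=O)(=O)C(F)(F)F
Why: A silyl triflate with a hindered pyridine base silylates primary and tertiary hydroxyls alike; the primary ether is the latent C8 aldehyde and the tertiary ether protects C10 through the organometallic steps.

Step 6
Reactants: 10 3-[(2R)-2,4-bis(triethylsilyloxy)butan-2-yl]cyclopent-2-en-1-one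
Product: 12 2-bromo-3-[(2R)-2,4-bis(triethylsilyloxy)butan-2-yl]cyclopent-2-en-1-one, via trans-dibromo ketone 11 (not isolated)
Conditions: Br2, CH2Cl2, 0 °C; then Et3N, 0 °C → rt
Reagents that add atoms: bromine, BrBr
Why: Bromine adds to the enone and base removes HBr through the acidic C5–H (E1cB), the standard route to 2-bromo-3-alkylcyclopentenones; the bromide is the handle for the later C5 anion.

Step 7
Reactants: 12 2-bromo-3-[(2R)-2,4-bis(triethylsilyloxy)butan-2-yl]cyclopent-2-en-1-one
Product: 13 6-bromo-7-[(2R)-2,4-bis(triethylsilyloxy)butan-2-yl]-1,4-dioxaspiro[4.4]non-6-ene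
Conditions: (Me3SiOCH2)2, Me3SiOTf (cat.), CH2Cl2, −78 → −20 °C
Reagents that add atoms: 1,2-bis(trimethylsilyloxy)ethane, C[Si](C)(C)OCCO[Si](C)(C)C
Why: Noyori acetalisation under aprotic conditions masks the C4 carbonyl without shifting the halogen-bearing double bond, as in the 2-bromocyclopentenone ketals used as α-keto vinyl anion equivalents.

Step 8
Reactants: 13 6-bromo-7-[(2R)-2,4-bis(triethylsilyloxy)butan-2-yl]-1,4-dioxaspiro[4.4]non-6-ene
Product: 14 (3R)-3-(6-bromo-1,4-dioxaspiro[4.4]non-6-en-7-yl)-3-(triethylsilyloxy)butanal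
Conditions: (COCl)2, DMSO, CH2Cl2, −78 → −30 °C; Et3N
Reagents that add atoms: none
Why: Under Swern conditions a primary triethylsilyl ether is cleaved and oxidised in one operation while the tertiary silyl ether stays, giving the C8 aldehyde.

Step 9
Reactants: 1 (R)-citramalic acid
Product: 15 (2R)-2-methylbutane-1,2,4-triol
Conditions: BH3·SMe2, B(OMe)3, THF, 0 °C → rt; MeOH
Reagents that add atoms: none
Why: Borane with trimethyl borate reduces both carboxyl groups of a hydroxy diacid without touching the carbinol centre that becomes C11.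

Step 10
Reactants: 15 (2R)-2-methylbutane-1,2,4-triol
Product: 16 2-[(4R)-2,2,4-trimethyl-1,3-dioxolan-4-yl]ethan-1-ol
Conditions: Me2C(OMe)2, TsOH (cat.), acetone, rt
Reagents that add atoms: 2,2-dimethoxypropane, COC(C)(C)OC
Why: Thermodynamic acetonide formation prefers the five-membered dioxolane of the 1,2-diol over the six-membered ring through the tertiary oxygen and the remote hydroxyl, leaving the C6 alcohol free.

Step 11
Reactants: 16 2-[(4R)-2,2,4-trimethyl-1,3-dioxolan-4-yl]ethan-1-ol
Product: 17 2-[(4R)-2,2,4-trimethyl-1,3-dioxolan-4-yl]acetic acid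
Conditions: TEMPO (cat.), NaClO2, NaOCl (cat.), MeCN, pH 6.7 phosphate buffer, 35 °C
Reagents that add atoms: sodium chlorite, [Na+].[O-]Cl=O
Why: Nitroxyl-catalysed chlorite oxidation takes the primary alcohol through the aldehyde to the acid at near-neutral pH, which the acetonide tolerates.

Step 12
Reactants: 17 2-[(4R)-2,2,4-trimethyl-1,3-dioxolan-4-yl]acetic acid; 18 (4S)-4-benzyl-1,3-oxazolidin-2-one
Product: 20 (4S)-4-benzyl-3-{2-[(4R)-2,2,4-trimethyl-1,3-dioxolan-4-yl]acetyl}-1,3-oxazolidin-2-one, via mixed pivalic anhydride 19 (not isolated)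
Conditions: t-BuCOCl, Et3N, THF, −20 °C; then 18, LiCl, rt
Reagents that add atoms: none
Why: Mixed-anhydride N-acylation of the oxazolidinone (LiCl-assisted) gives the Evans imide without strong base.

Step 13
Reactants: 20 (4S)-4-benzyl-3-{2-[(4R)-2,2,4-trimethyl-1,3-dioxolan-4-yl]acetyl}-1,3-oxazolidin-2-one; 14 (3R)-3-(6-bromo-1,4-dioxaspiro[4.4]non-6-en-7-yl)-3-(triethylsilyloxy)butanal
Product: 22 (4S)-4-benzyl-3-[(2R,3R,5R)-5-(6-bromo-1,4-dioxaspiro[4.4]non-6-en-7-yl)-3-hydroxy-5-(triethylsilyloxy)-2-[(4R)-2,2,4-trimethyl-1,3-dioxolan-4-yl]hexanoyl]-1,3-oxazolidin-2-one, via Z-boron enolate 21 (not isolated)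
Conditions: n-Bu2BOTf, Et3N, CH2Cl2, −78 → 0 °C; then 14, −78 → 0 °C; pH 7 buffer, H2O2, MeOH
Reagents that add atoms: none
Why: Evans syn-aldol: the Z-boron enolate reacts through a Zimmerman–Traxler chair on the face away from the benzyl group, so the (4S)-auxiliary fixes C7 and C8 in the syn relationship and absolute sense of the target, irrespective of the remote C10 and C11 centres.

Step 14
Reactants: 22 Evans aldol adduct
Product: 23 (2R,3R,5R)-5-(6-bromo-1,4-dioxaspiro[4.4]non-6-en-7-yl)-3-hydroxy-N-methoxy-N-methyl-5-(triethylsilyloxy)-2-[(4R)-2,2,4-trimethyl-1,3-dioxolan-4-yl]hexanamide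
Conditions: MeNHOMe·HCl, AlMe3, CH2Cl2, −20 → 0 °C
Reagents that add atoms: N,O-dimethylhydroxylamine hydrochloride, CNOC.Cl
Why: Aluminium amide transamination of the aldol imide, assisted by the free β-hydroxyl, gives the Weinreb amide and releases the auxiliary.

Step 15
Reactants: 23 hydroxy Weinreb amide
Product: 24 (2R,3R,5R)-5-(6-bromo-1,4-dioxaspiro[4.4]non-6-en-7-yl)-3-(tert-butyldimethylsilyloxy)-N-methoxy-N-methyl-5-(triethylsilyloxy)-2-[(4R)-2,2,4-trimethyl-1,3-dioxolan-4-yl]hexanamide
Conditions: t-BuMe2SiOTf, 2,6-lutidine, CH2Cl2, −78 → 0 °C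
Reagents that add atoms: tert-butyldimethylsilyl triflate, CC(C)(C)[Si](C)(C)OS(=O)(=O)C(F)(F)F
Why: Silyl triflate protection of the hindered secondary C8 hydroxyl; this ether has to outlast the triethylsilyl ether at C10.

Step 16
Reactants: 24 bromo Weinreb amide
Product: 26 bicyclic enone (C6 ketone in the seven-membered ring C5–C10/C1, C1=C5 ring-fusion alkene, C4 ethylene ketal, C7 dioxolanyl, C8 OTBS, C10 methyl and OTES), via vinyllithium 25 (not isolated)
Conditions: t-BuLi (2.1 equiv), THF, −78 → −20 °C; aq. NH4Cl
Reagents that add atoms: none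
Why: Parham-type cyclisation: bromine–lithium exchange gives the C5 vinyllithium, which is acylated by the tethered Weinreb amide to close the seven-membered ring; the chelated tetrahedral intermediate prevents over-addition, and C5 stays sp2 so the C6 oxygen is never β to an enolisable carbonyl.

Step 17
Reactants: 26 bicyclic enone
Product: 27 bicyclic allylic alcohol (C6 hydroxyl cis to the C7 dioxolanyl group; otherwise as 26)
Conditions: NaBH4, CeCl3·7H2O, MeOH, −40 °C
Reagents that add atoms: none
Why: Luche 1,2-reduction; hydride should approach the C6 carbonyl from the face opposite the bulky C7 dioxolanyl group, giving the alcohol cis to that group, which is the configuration that becomes 6R in the target.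

Step 18
Reactants: 27 bicyclic allylic alcohol
Product: 28 epoxy alcohol (C1/C5 oxirane syn to the C6 hydroxyl, C4 ethylene ketal)
Conditions: mCPBA, NaHCO3, CH2Cl2, 0 °C
Reagents that add atoms: 3-chloroperoxybenzoic acid, OOC(=O)c1cccc(Cl)c1
Why: Hydroxyl-directed peracid epoxidation (Henbest) of an electron-rich tetrasubstituted alkene delivers oxygen syn to the C6 hydroxyl; both oxirane centres are erased in step 20, so this face selectivity is not critical.

Step 19
Reactants: 28 epoxy alcohol ketal
Product: 29 ring-fused 2,3-epoxycyclopentanone (C4 ketone, C1/C5 oxirane, C6 OH, C7 dioxolanyl, C8 OTBS, C10 methyl and OTES)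
Conditions: PPTS, acetone/H2O, 40 °C
Reagents that add atoms: water, O
Why: Mild acetal hydrolysis removes the dioxolane while the silyl ethers, the acetonide and the oxirane persist, which unveils the epoxy ketone needed for fragmentation.

Step 20
Reactants: 29 ring-fused 2,3-epoxycyclopentanone
Product: 31 cyclodec-4-yn-1-one (C1 ketone, C4≡C5, C6 OH, C7 dioxolanyl, C8 OTBS, C10 methyl and OTES), via epoxy tosylhydrazone 30 (not isolated)
Conditions: TsNHNH2, AcOH/CH2Cl2 (1:1), −20 °C → rt
Reagents that add atoms: none
Why: Condensation of TsNHNH2 with the C4 carbonyl gives the epoxy tosylhydrazone 30, and loss of the N–H proton lets the hydrazone nitrogen open the oxirane at C5 to an azo-ene (C4=C5) with an alkoxide on C1. The alkoxide re-forms a carbonyl at C1 while the C1–C5 σ-bond breaks and C4≡C5 forms, with loss of sulfinate and N2 (Eschenmoser–Tanabe fragmentation). The closest known reaction type is the fragmentation of ring-fused 2,3-epoxycyclopentanones to cycloalk-4-ynones, as in the macrocyclic musk syntheses. No ring is closed by bond formation: the ten-membered ring appears when the bond shared by the five- and seven-membered rings is cut, so no exo/endo closure mode applies and no dilution is needed. No stereocentre is created; the two oxirane centres vanish, and C6, C7, C8, C10 and C11 are not at reacting carbons. The selectivity needed is hydrazone-triggered fragmentation over acid opening of the oxirane or Wharton-type reduction: C4 is the only carbonyl, C5 has no hydrogen, and the bicyclic frame holds the C1–C5 and C5–O bonds in the alignment the fragmentation needs. The free C6 hydroxyl and the silyl ethers are spectators in cold AcOH/CH2Cl2.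

Step 21
Reactants: 31 cyclodec-4-yn-1-one (C10 OTES)
Product: 32 α-hydroxy ketone (C10 OH free; otherwise as 31)
Conditions: HF·pyridine, pyridine, THF, 0 °C
Reagents that add atoms: none
Why: Buffered HF·pyridine cleaves the triethylsilyl ether much faster than the hindered secondary tert-butyldimethylsilyl ether, freeing the C10 hydroxyl as the chelating group for the next step.

Step 22
Reactants: 32 α-hydroxy ketone
Product: 33 anti-1,10-diol (C1 OH, C10 OH, C6 OH, C4≡C5)
Conditions: Zn(BH4)2 (from ZnCl2, NaBH4), Et2O, −20 °C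
Reagents that add atoms: none
Why: Chelation-controlled reduction: zinc bridges the C1 carbonyl and the C10 hydroxyl (Cram chelate) and hydride enters past the C10 methyl, the smaller flank, giving the anti diol whose C1 oxygen is placed for later displacement with inversion.

Step 23
Reactants: 33 anti-1,10-diol
Product: 34 C1/C10 acetonide (C6 OH free, C4≡C5)
Conditions: Me2C(OMe)2, PPTS, CH2Cl2, rt
Reagents that add atoms: 2,2-dimethoxypropane, COC(C)(C)OC
Why: Acetonide formation selects the vicinal diol over the isolated C6 hydroxyl, so C1 is masked and C6 is the only free alcohol.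

Step 24
Reactants: 34 cyclodecyne acetonide
Product: 36 (4Z)-cyclodecene (C4 methyl, C5 H, C6 OH), via alkenylmagnesium alkoxide 35 (not isolated)
Conditions: MeMgBr (6 equiv), Fe(acac)3 (0.2 equiv), THF, −78 → 0 °C; aq. NH4Cl
Reagents that add atoms: methylmagnesium bromide, C[Mg]Br
Why: Iron-catalysed, alkoxide-directed syn-carbomagnesiation of a propargylic alcohol: methyl goes to the alkyne carbon distal to the C6 alkoxide (C4) and magnesium to C5; protonation gives the trisubstituted alkene whose ring bonds are cis, i.e. 4Z.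

Step 25
Reactants: 37 angelic acid
Product: 38 (Z)-2-methylbut-2-enoic 2,4,6-trichlorobenzoic anhydride
Conditions: 2,4,6-Cl3C6H2COCl, Et3N, toluene, 0 °C → rt; filtration of Et3N·HCl; solution kept cold
Reagents that add atoms: 2,4,6-trichlorobenzoyl chloride, O=C(Cl)c1c(Cl)cc(Cl)cc1Cl
Why: Yamaguchi activation: triethylammonium angelate displaces chloride from the hindered aroyl chloride to give the mixed anhydride; no nucleophilic catalyst and no heating are involved, so the Z geometry of the acid is kept. One filtered batch supplies the angeloyl group for steps 26 and 30.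

Step 26
Reactants: 36 (4Z)-cyclodecenol; 38 (Z)-2-methylbut-2-enoic 2,4,6-trichlorobenzoic anhydride
Product: 39 C6 angelate (C1/C10 acetonide, C8 OTBS, C7 dioxolanyl)
Conditions: 38 (3 equiv), Et3N, toluene, 75 °C
Reagents that add atoms: none
Why: Yamaguchi-type esterification of the only free hydroxyl: the alcohol attacks the angeloyl carbonyl because the aroyl carbonyl is shielded by its two ortho chlorines; heating without a nucleophilic catalyst is the established way to transfer an angeloyl group without isomerisation to the tiglate.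

Step 27
Reactants: 39 protected C6 angelate
Product: 40 pentaol (C1, C8, C10, C11, C12 hydroxyls free; C6 angelate)
Conditions: HF (48% aq.), MeCN, 0 °C → rt
Reagents that add atoms: none
Why: Aqueous HF cleaves the silyl ether and hydrolyses both isopropylidene ketals; the epoxide is not yet present, so acid is tolerable at this stage.

Step 28
Reactants: 40 pentaol
Product: 42 trans-fused 12,8-lactone (C1 OH, C10 OH, C11 OH, C6 angelate), via hydroxy acid 41 (not isolated)
Conditions: TEMPO (cat.), NaClO2, NaOCl (cat.), MeCN, pH 6.7 buffer, 35 °C; then pH 3, rt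
Reagents that add atoms: sodium chlorite, [Na+].[O-]Cl=O
Why: Nitroxyl/chlorite oxidation converts the only primary alcohol to the acid without a glycol-cleaving oxidant, and the γ-hydroxy acid closes onto the C8 hydroxyl on acidification; the fusion is trans because C7 and C8 are already fixed.

Step 29
Reactants: 42 diol lactone
Product: 44 1,10-epoxy-11-hydroxy lactone (C6 angelate), via C1 mesylate 43 (not isolated)
Conditions: MeSO2Cl, Et3N, CH2Cl2, −20 °C; then DBU, rt
Reagents that add atoms: none
Why: The C1 hydroxyl is the only secondary alcohol left and is mesylated selectively; the C10 alkoxide then displaces it (3-exo-tet, inversion at C1), turning the anti diol into the trans-oxirane (1R,10R).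

Step 30
Reactants: 44 1,10-epoxy-11-hydroxy lactone; 38 (Z)-2-methylbut-2-enoic 2,4,6-trichlorobenzoic anhydride
Product: 45 target, (1R,4Z,6R,7S,8R,10R,11R)-6,11-bis(angeloyloxy)-1,10-epoxygermacr-4-en-12,8-olide
Conditions: 44, LiN(SiMe3)2 (1.05 equiv), THF, −78 °C; then 38 (toluene solution), −78 → 0 °C
Reagents that add atoms: none
Why: Acylation of the lithium alkoxide of the tertiary α-hydroxy lactone by the mixed anhydride at its less hindered angeloyl carbonyl; low temperature and a non-nucleophilic base protect the Z geometry, the oxirane and the lactone.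

## Compound list

1 | (R)-citramalic acid | C[C@@](O)(CC(=O)O)C(=O)O | starting material
2 | 2-[(4R)-2,2,4-trimethyl-5-oxo-1,3-dioxolan-4-yl]acetic acid | C[C@@]1(CC(=O)O)C(=O)OC(C)(C)O1 | intermediate
3 | (5R)-5-(2-hydroxyethyl)-2,2,5-trimethyl-1,3-dioxolan-4-one (not isolated) | C[C@@]1(CCO)C(=O)OC(C)(C)O1 | intermediate
4 | (3R)-3-hydroxy-3-methyloxolan-2-one | C[C@@]1(O)CCOC1=O | intermediate
5 | 2-(2-bromoethyl)-2-methyl-1,3-dioxolane | BrCCC1(C)OCCO1 | starting material
6 | [2-(2-methyl-1,3-dioxolan-2-yl)ethyl]magnesium bromide (not isolated) | CC1(CC[Mg]Br)OCCO1 | intermediate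
7 | (4R)-4,6-dihydroxy-4-methyl-1-(2-methyl-1,3-dioxolan-2-yl)hexan-3-one | OCC[C@@](C)(O)C(=O)CCC1(C)OCCO1 | intermediate
8 | (6R)-6,8-dihydroxy-6-methyloctane-2,5-dione (not isolated) | OCC[C@@](C)(O)C(=O)CCC(C)=O | intermediate
9 | 3-[(2R)-2,4-dihydroxybutan-2-yl]cyclopent-2-en-1-one | OCC[C@@](C)(O)C1=CC(=O)CC1 | intermediate
10 | 3-[(2R)-2,4-bis(triethylsilyloxy)butan-2-yl]cyclopent-2-en-1-one | CC[Si](CC)(CC)OCC[C@@](C)(O[Si](CC)(CC)CC)C1=CC(=O)CC1 | intermediate
11 | trans-2,3-dibromo-3-[(2R)-2,4-bis(triethylsilyloxy)butan-2-yl]cyclopentan-1-one (not isolated; one trans diastereomer drawn) | CC[Si](CC)(CC)OCC[C@@](C)(O[Si](CC)(CC)CC)[C@]1(Br)CCC(=O)[C@@H]1Br | intermediate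
12 | 2-bromo-3-[(2R)-2,4-bis(triethylsilyloxy)butan-2-yl]cyclopent-2-en-1-one | CC[Si](CC)(CC)OCC[C@@](C)(O[Si](CC)(CC)CC)C1=C(Br)C(=O)CC1 | intermediate
13 | 6-bromo-7-[(2R)-2,4-bis(triethylsilyloxy)butan-2-yl]-1,4-dioxaspiro[4.4]non-6-ene | CC[Si](CC)(CC)OCC[C@@](C)(O[Si](CC)(CC)CC)C1=C(Br)C2(CC1)OCCO2 | intermediate
14 | (3R)-3-(6-bromo-1,4-dioxaspiro[4.4]non-6-en-7-yl)-3-(triethylsilyloxy)butanal | O=CC[C@@](C)(O[Si](CC)(CC)CC)C1=C(Br)C2(CC1)OCCO2 | intermediate
15 | (2R)-2-methylbutane-1,2,4-triol | C[C@@](O)(CCO)CO | intermediate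
16 | 2-[(4R)-2,2,4-trimethyl-1,3-dioxolan-4-yl]ethan-1-ol | OCC[C@]1(C)COC(C)(C)O1 | intermediate
17 | 2-[(4R)-2,2,4-trimethyl-1,3-dioxolan-4-yl]acetic acid | OC(=O)C[C@]1(C)COC(C)(C)O1 | intermediate
18 | (4S)-4-benzyl-1,3-oxazolidin-2-one | O=C1N[C@@H](Cc2ccccc2)CO1 | starting material
19 | 2,2-dimethylpropanoic 2-[(4R)-2,2,4-trimethyl-1,3-dioxolan-4-yl]acetic anhydride (not isolated) | CC(C)(C)C(=O)OC(=O)C[C@]1(C)COC(C)(C)O1 | intermediate
20 | (4S)-4-benzyl-3-{2-[(4R)-2,2,4-trimethyl-1,3-dioxolan-4-yl]acetyl}-1,3-oxazolidin-2-one | O=C(C[C@]1(C)COC(C)(C)O1)N2[C@@H](Cc3ccccc3)COC2=O | intermediate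
21 | (Z)-dibutylboron enolate of 20 (not isolated) | CCCCB(CCCC)O/C(=C\[C@]1(C)COC(C)(C)O1)N2[C@@H](Cc3ccccc3)COC2=O | intermediate
22 | (4S)-4-benzyl-3-[(2R,3R,5R)-5-(6-bromo-1,4-dioxaspiro[4.4]non-6-en-7-yl)-3-hydroxy-5-(triethylsilyloxy)-2-[(4R)-2,2,4-trimethyl-1,3-dioxolan-4-yl]hexanoyl]-1,3-oxazolidin-2-one | O=C(N1[C@@H](Cc2ccccc2)COC1=O)[C@@H]([C@]3(C)COC(C)(C)O3)[C@H](O)C[C@@](C)(O[Si](CC)(CC)CC)C4=C(Br)C5(CC4)OCCO5 | intermediate
23 | (2R,3R,5R)-5-(6-bromo-1,4-dioxaspiro[4.4]non-6-en-7-yl)-3-hydroxy-N-methoxy-N-methyl-5-(triethylsilyloxy)-2-[(4R)-2,2,4-trimethyl-1,3-dioxolan-4-yl]hexanamide | CON(C)C(=O)[C@@H]([C@]1(C)COC(C)(C)O1)[C@H](O)C[C@@](C)(O[Si](CC)(CC)CC)C2=C(Br)C3(CC2)OCCO3 | intermediate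
24 | 3-O-tert-butyldimethylsilyl ether of 23 | CON(C)C(=O)[C@@H]([C@]1(C)COC(C)(C)O1)[C@H](O[Si](C)(C)C(C)(C)C)C[C@@](C)(O[Si](CC)(CC)CC)C2=C(Br)C3(CC2)OCCO3 | intermediate
25 | C5 vinyllithium derived from 24 (not isolated) | CON(C)C(=O)[C@@H]([C@]1(C)COC(C)(C)O1)[C@H](O[Si](C)(C)C(C)(C)C)C[C@@](C)(O[Si](CC)(CC)CC)C2=C([Li])C3(CC2)OCCO3 | intermediate
26 | bicyclic enone: C6 ketone, C1=C5 ring-fusion alkene, C4 ethylene ketal, C7 [(4R)-2,2,4-trimethyl-1,3-dioxolan-4-yl], C8 OTBS, C10 methyl/OTES (configurations of 24) | O=C1[C@@H]([C@]2(C)COC(C)(C)O2)[C@H](O[Si](C)(C)C(C)(C)C)C[C@@](C)(O[Si](CC)(CC)CC)C3=C1C4(CC3)OCCO4 | intermediate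
27 | allylic alcohol from 26, C6 OH cis to the C7 dioxolanyl group | O[C@H]1[C@@H]([C@]2(C)COC(C)(C)O2)[C@H](O[Si](C)(C)C(C)(C)C)C[C@@](C)(O[Si](CC)(CC)CC)C3=C1C4(CC3)OCCO4 | intermediate
28 | C1/C5 epoxide of 27, oxirane syn to C6 OH, C4 ethylene ketal | O[C@H]1[C@@H]([C@]2(C)COC(C)(C)O2)[C@H](O[Si](C)(C)C(C)(C)C)C[C@@](C)(O[Si](CC)(CC)CC)[C@@]34O[C@@]13C5(CC4)OCCO5 | intermediate
29 | ring-fused 2,3-epoxycyclopentanone: C4 ketone, C1/C5 oxirane, C6 OH, C7 dioxolanyl, C8 OTBS, C10 methyl/OTES | O[C@H]1[C@@H]([C@]2(C)COC(C)(C)O2)[C@H](O[Si](C)(C)C(C)(C)C)C[C@@](C)(O[Si](CC)(CC)CC)[C@@]34O[C@@]13C(=O)CC4 | intermediate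
30 | C4 tosylhydrazone of 29 (not isolated) | O[C@H]1[C@@H]([C@]2(C)COC(C)(C)O2)[C@H](O[Si](C)(C)C(C)(C)C)C[C@@](C)(O[Si](CC)(CC)CC)[C@@]34O[C@@]13C(=NNS(=O)(=O)c5ccc(C)cc5)CC4 | intermediate
31 | cyclodec-4-yn-1-one: C6 OH, C7 dioxolanyl, C8 OTBS, C10 methyl/OTES | O[C@H]1[C@@H]([C@]2(C)COC(C)(C)O2)[C@H](O[Si](C)(C)C(C)(C)C)C[C@@](C)(O[Si](CC)(CC)CC)C(=O)CCC#C1 | intermediate
32 | 10-hydroxy-cyclodec-4-yn-1-one (C10 OH free; otherwise as 31) | O[C@H]1[C@@H]([C@]2(C)COC(C)(C)O2)[C@H](O[Si](C)(C)C(C)(C)C)C[C@@](C)(O)C(=O)CCC#C1 | intermediate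
33 | cyclodec-4-yne-1,6,10-triol derivative, anti-1,10-diol | O[C@H]1[C@@H]([C@]2(C)COC(C)(C)O2)[C@H](O[Si](C)(C)C(C)(C)C)C[C@@](C)(O)[C@@H](O)CCC#C1 | intermediate
34 | C1/C10 acetonide of 33 | O[C@H]1[C@@H]([C@]2(C)COC(C)(C)O2)[C@H](O[Si](C)(C)C(C)(C)C)C[C@@]3(C)OC(C)(C)O[C@H]3CCC#C1 | intermediate
35 | C5 alkenylmagnesium bromide, C6 bromomagnesium alkoxide (not isolated) | Br[Mg]O[C@H]1[C@@H]([C@]2(C)COC(C)(C)O2)[C@H](O[Si](C)(C)C(C)(C)C)C[C@@]3(C)OC(C)(C)O[C@H]3CC/C(C)=C1/[Mg]Br | intermediate
36 | (4Z)-4-methylcyclodec-4-en-6-ol derivative (C1/C10 acetonide, C8 OTBS, C7 dioxolanyl) | O[C@H]1[C@@H]([C@]2(C)COC(C)(C)O2)[C@H](O[Si](C)(C)C(C)(C)C)C[C@@]3(C)OC(C)(C)O[C@H]3CC/C(C)=C\1 | intermediate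
37 | angelic acid, (Z)-2-methylbut-2-enoic acid | C/C=C(/C)C(=O)O | starting material
38 | (Z)-2-methylbut-2-enoic 2,4,6-trichlorobenzoic anhydride | C/C=C(/C)C(=O)OC(=O)c1c(Cl)cc(Cl)cc1Cl | intermediate
39 | C6 angelate of 36 | C/C=C(/C)C(=O)O[C@H]1[C@@H]([C@]2(C)COC(C)(C)O2)[C@H](O[Si](C)(C)C(C)(C)C)C[C@@]3(C)OC(C)(C)O[C@H]3CC/C(C)=C\1 | intermediate
40 | pentaol: C1, C8, C10, C11, C12 hydroxyls free, C6 angelate, 4Z alkene | C/C=C(/C)C(=O)O[C@H]1[C@@H]([C@@](C)(O)CO)[C@H](O)C[C@@](C)(O)[C@@H](O)CC/C(C)=C\1 | intermediate
41 | C12 carboxylic acid of 40 (not isolated) | C/C=C(/C)C(=O)O[C@H]1[C@@H]([C@@](C)(O)C(=O)O)[C@H](O)C[C@@](C)(O)[C@@H](O)CC/C(C)=C\1 | intermediate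
42 | 6-angeloyloxy-1,10,11-trihydroxygermacr-4Z-en-12,8-olide | C/C=C(/C)C(=O)O[C@H]1[C@H]2[C@@](C)(O)C(=O)O[C@@H]2C[C@@](C)(O)[C@@H](O)CC/C(C)=C\1 | intermediate
43 | C1 methanesulfonate of 42 (not isolated) | C/C=C(/C)C(=O)O[C@H]1[C@H]2[C@@](C)(O)C(=O)O[C@@H]2C[C@@](C)(O)[C@@H](OS(C)(=O)=O)CC/C(C)=C\1 | intermediate
44 | 6-angeloyloxy-1,10-epoxy-11-hydroxygermacr-4Z-en-12,8-olide | C/C=C(/C)C(=O)O[C@H]1[C@H]2[C@@](C)(O)C(=O)O[C@@H]2C[C@@]3(C)O[C@@H]3CC/C(C)=C\1 | intermediate
45 | (1R,4Z,6R,7S,8R,10R,11R)-6,11-bis(angeloyloxy)-1,10-epoxygermacr-4-en-12,8-olide | C/C=C(/C)C(=O)O[C@@H]1/C=C(/C)CC[C@H]2O[C@]2(C)C[C@H]2OC(=O)[C@](C)(OC(=O)/C(C)=C\C)[C@H]12 | target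

## Step count and risks

Total: 30 steps. Longest linear sequence: 25 steps (steps 1–8, 13–24 and 26–30 from 1); steps 9–12 form the side branch to imide 20, and step 25 prepares the angeloyl donor 38.

**Step 20 (key step).** Hydrazone formation at the hindered C4 carbonyl may lag behind acid-induced opening or semipinacol shift of the tetrasubstituted oxirane, because acid is needed for the tosylhydrazone to ionise. Fallback: from 29, condensation with 1-amino-trans-2,3-diphenylaziridine gives the N-aziridinyl imine F1, which is isolated and heated in toluene. The same C1–C5 cleavage then runs without acid, with loss of stilbene and N2, and returns to 31.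

**Step 16.** After bromine–lithium exchange the vinyllithium may be quenched by proton transfer from C7–H, or may attack the crowded C6 carbonyl too slowly, so that reduced open-chain material results. Fallback: from 24, copper-catalysed halogen exchange (CuI, NaI, trans-N,N'-dimethylcyclohexane-1,2-diamine, dioxane) gives the vinyl iodide F2. i-Bu2AlH reduces its amide to the aldehyde F3. CrCl2 with catalytic NiCl2 in DMSO then closes the seven-membered ring by Nozaki–Hiyama–Kishi addition and gives the C6 carbinol 27 directly, bypassing 26.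

**Step 17.** Facial selectivity of hydride delivery may be poor, because the C8 silyl ether lies on the face opposite the C7 side chain and may offset it. Fallback: from 26, if reduction favours the C6 epimer F4, Mitsunobu inversion with 4-nitrobenzoic acid (PPh3, DIAD) gives the ester F5 with the configuration of 27, and K2CO3/MeOH releases 27.

**Step 22.** Chelation control may be lost, because the conformation of the ten-membered ring may dictate peripheral attack and the C6 hydroxyl competes for zinc. Fallback: from 32, control is moved from the substrate to a catalyst by asymmetric transfer hydrogenation with RuCl[(S,S)-TsDPEN](p-cymene) or its enantiomer in HCO2H/Et3N, which reduces α-hydroxy ketones and leaves alkynes. The enantiomer matched to the required C1 configuration would be used, and the route is rejoined at 33 without a new intermediate.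

**Step 24.** The hindered, ring-constrained alkyne may react sluggishly, which would allow loss of regiocontrol (methyl to C5) or simple hydromagnesiation. Fallback: from 34, platinum-catalysed syn-hydrosilylation (Et3SiH, PtCl2, XPhos) places silicon on C4 and gives the vinylsilane F6. N-Iodosuccinimide in (CF3)2CHOH exchanges silicon for iodine with retention to give the vinyl iodide F7. Suzuki methylation (trimethylboroxine, Pd(PPh3)4, K2CO3) returns to 36.

**Step 30.** The tertiary alkoxide may acylate slowly, leaving time for isomerisation of the angeloyl group to tigloyl or for acyl transfer from O6. Fallback: from 44, esterification with 2-[bis(2,2,2-trifluoroethoxy)phosphoryl]propanoic acid (DCC, DMAP) gives the phosphonate ester F8. Still–Gennari olefination with acetaldehyde (KN(SiMe3)2, 18-crown-6, THF, −78 °C) then builds the (Z)-2-methylbut-2-enoate on the molecule and gives 45.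

## Further compounds

F1 | step 20 | N-(trans-2,3-diphenylaziridin-1-yl)imine of 29 (one diastereomer drawn) | O[C@H]1[C@@H]([C@]2(C)COC(C)(C)O2)[C@H](O[Si](C)(C)C(C)(C)C)C[C@@](C)(O[Si](CC)(CC)CC)[C@@]34O[C@@]13C(=NN5[C@@H](c6ccccc6)[C@@H]5c7ccccc7)CC4
F2 | step 16 | vinyl iodide analogue of 24 | CON(C)C(=O)[C@@H]([C@]1(C)COC(C)(C)O1)[C@H](O[Si](C)(C)C(C)(C)C)C[C@@](C)(O[Si](CC)(CC)CC)C2=C(I)C3(CC2)OCCO3
F3 | step 16 | C6 aldehyde from F2 | O=C[C@@H]([C@]1(C)COC(C)(C)O1)[C@H](O[Si](C)(C)C(C)(C)C)C[C@@](C)(O[Si](CC)(CC)CC)C2=C(I)C3(CC2)OCCO3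
F4 | step 17 | C6 epimer of 27 | O[C@@H]1[C@@H]([C@]2(C)COC(C)(C)O2)[C@H](O[Si](C)(C)C(C)(C)C)C[C@@](C)(O[Si](CC)(CC)CC)C3=C1C4(CC3)OCCO4
F5 | step 17 | 4-nitrobenzoate of 27 | O=C(O[C@H]1[C@@H]([C@]2(C)COC(C)(C)O2)[C@H](O[Si](C)(C)C(C)(C)C)C[C@@](C)(O[Si](CC)(CC)CC)C3=C1C4(CC3)OCCO4)c5ccc(cc5)[N+](=O)[O-]
F0 | step 22 | none | none
F6 | step 24 | C4 triethylsilyl (4E)-cyclodecenol | O[C@H]1[C@@H]([C@]2(C)COC(C)(C)O2)[C@H](O[Si](C)(C)C(C)(C)C)C[C@@]3(C)OC(C)(C)O[C@H]3CC/C([Si](CC)(CC)CC)=C\1
F7 | step 24 | C4 iodo (4E)-cyclodecenol | O[C@H]1[C@@H]([C@]2(C)COC(C)(C)O2)[C@H](O[Si](C)(C)C(C)(C)C)C[C@@]3(C)OC(C)(C)O[C@H]3CC/C(I)=C\1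
F8 | step 30 | C11 2-[bis(2,2,2-trifluoroethoxy)phosphoryl]propanoate of 44 (mixture at the phosphonate carbon) | C/C=C(/C)C(=O)O[C@H]1[C@H]2[C@@](C)(OC(=O)C(C)P(=O)(OCC(F)(F)F)OCC(F)(F)F)C(=O)O[C@@H]2C[C@@]3(C)O[C@@H]3CC/C(C)=C\1
A1 | alternative 1 | isoxazoline-bridged ten-membered carbocycle | CC(C)(C)[Si](C)(C)O[C@@H]1/C=C(/C)CC[C@H](OCc2ccc(OC)cc2)[C@@]3(C)CC(=NO3)[C@@H]1[C@@](C)(OCOC)C(=O)OC
A2 | alternative 1 | open-chain C8 aldoxime with C9=C10 alkene | CC(C)(C)[Si](C)(C)O[C@H](/C=C(/C)CC[C@H](OCc1ccc(OC)cc1)C(C)=C)[C@H](C=NO)[C@@](C)(OCOC)C(=O)OC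
A3 | alternative 2 | cis-anti-cis tricyclic photoadduct with fused lactone | O=C1[C@@H]2[C@@]3(C)CC[C@H]3[C@]2(C)C[C@H]4OC(=O)[C@](C)(OCOC)[C@H]14
A4 | alternative 2 | 3-methylcyclohexenone lactone | O=C1C=C(C)C[C@H]2OC(=O)[C@](C)(OCOC)[C@H]12
A5 | alternative 2 | 1-methylcyclobutene | CC1=CCC1
A6 | alternative 3 | 6-hydroxy-11-O-angeloyl epoxy germacrenolide | O[C@@H]1/C=C(/C)CC[C@H]2O[C@]2(C)C[C@H]2OC(=O)[C@](C)(OC(=O)/C(C)=C\C)[C@H]12
A7 | alternative 3 | seco (Z)-C5 vinyl iodide C6 aldehyde | O=C[C@H]1[C@@](C)(OC(=O)/C(C)=C\C)C(=O)O[C@@H]1C[C@@]2(C)O[C@@H]2CC/C(C)=C\I
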